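## Analysis of the target

Compound 16 is a (2S)-flavan, numbered in the usual way: ring A is the benzo ring (C4a–C8a), ring C the dihydropyran (O1, C2, C3, C4) and ring B the 2-aryl group (C1′–C6′). The only stereocentre is C2, an ether carbon benzylic to ring B. Rings A and C carry no other functional group, so C2 must be set as S directly and cannot be corrected later. C2 lies para to the free 4′-OH, so acid, base or prolonged heat can open the O1–C2 bond through a para-quinone methide and erase the configuration. Three C5 units decorate the core: a 2-methylbut-3-en-2-yl (1,1-dimethylallyl) group at C6 of ring A, and 3-methylbut-2-enyl (prenyl) groups at C2′ and C5′ of ring B.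

The feature that drives the plan: C6, C2′ and C5′ each sit ortho to a phenolic oxygen (O7, O3′ and O4′). Each C5 unit is the allyl-transposed image of the ether that would sit on that oxygen: a prenyl ether on O7, and 1,1-dimethylallyl ethers on O3′ and O4′.

Sensitive groups are the air-sensitive catechol, the ortho-prenylphenols (acid closes them to chromans), the ortho-(1,1-dimethylallyl)phenol (prone to the abnormal Claisen rearrangement and to cyclisation), and four C=C bonds that rule out late hydrogenation. The hard parts are the pentasubstituted ring B with C2′ wedged between C1′ and O3′, the quaternary benzylic carbon at C6 (C6 versus C8), and keeping C2 intact while all of this is installed.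

## Retrosynthetic reasoning

**16 from 15.** The three phenols are masked as acetates in 15. Only three O–acyl bonds are cut. Acetates are chosen because they form in the flask of the key step and leave under cold, weakly basic conditions that do not open ring C.

**15 from 13 (key disconnection).** The bonds C6–C(quaternary), C2′–CH2 and C5′–CH2 are cut, and each C5 unit is returned with allyl inversion to the neighbouring oxygen. This gives the tris-ether 13, which has no carbon substituent on either arene beyond the flavan skeleton. These are the only three C–C bonds that are not part of the core, and each is the retron of an aromatic [3,3] shift. The forward reaction must run three Claisen rearrangements in one flask, two of them at low temperature on ring B (through 14) and one at high temperature on ring A, with each phenol acetylated as it appears.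

**13 from 10 and 11.** The O7–CH2 bond is cut. The silyl ether of 10 is the only group that fluoride removes while the tertiary allyl ethers stay, and the phenoxide 12 formed in the flask is alkylated directly by 11.

**10 from 7 and 9.** The two O–C(tertiary) bonds on ring B are cut. The forward reaction is an allylic etherification under zerovalent palladium catalysis that must deliver the more substituted allyl terminus to oxygen. Reagent 9 comes from alcohol 8 in one step.

**7 from 6.** The two benzyl ethers are cut. Hydrogenolysis is placed here because it is the last point at which the molecule contains no C=C bond.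

**6 from 5 and 5 from 4.** The C4 oxygen is removed in two reliable operations: hydride reduction of the ketone and ionic deoxygenation of the resulting benzylic alcohol. The ketone is the relic of the step that sets C2.

**4 from 2 and 3.** The C2–C1′ bond is cut. This joins the two halves and sets C2 in one catalytic operation from an achiral chromone and an achiral arylboronic acid. Because the two ring-B prenyl groups arrive later, 3 has no ortho substituent and the coupling partner is unhindered. Chromone 2 is the silyl ether of commercial 1.

## Alternatives that were turned down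

**Alternative 1:** the textbook route. O1–C2 and C3–C4 are cut. A ring-B acetophenone and a ring-A salicylaldehyde, both already prenylated, are condensed (Claisen–Schmidt), the enone is reduced, and the ketone is reduced asymmetrically to the (R)-carbinol A1. Ring C is then closed by Mitsunobu etherification with inversion.
- Each arene must be prenylated separately; the 2,5-diprenyl-3,4-dioxygenated acetophenone alone needs about as many steps as the whole route below.
- The acetyl group sits beside an ortho prenyl group, which hinders both condensation and reduction.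
- The enone C=C must be reduced next to three other alkenes.
- A1 is a para-oxygenated benzylic alcohol, so Mitsunobu activation tends toward ionisation and loss of configuration at the only stereocentre.
- Several protecting groups must be added and removed.

**Alternative 2:** O1–C2 and C3–C4 are cut together. The forward key step is an inverse-demand hetero-Diels–Alder reaction between the ring-A ortho-quinone methide A3 and the ring-B styrene A2, which builds ring C from two finished arenes.
- The only stereocentre arises from the face of an unfunctionalised styrene attacked by an unsubstituted methide; neither partner offers a handle for a chiral catalyst, so a racemate and a resolution are expected.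
- A2 carries two electron-rich trisubstituted alkenes that are themselves good dienophiles for A3.
- Both partners still need their own regioselective prenylation sequences.

**Alternative 3:** O1–C2 alone is cut, as the last bond. The racemic carbinol A4 is dehydrated by a chiral Brønsted acid to the para-quinone methide A5, and the ring-A phenol adds in an enantioselective oxa-1,6-addition.
- The feature that makes this possible (4′-OH para to C2) also lets the same acid re-ionise 16, so the configuration is under kinetic control only as long as the product does not revert.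
- The ortho-prenylphenols of A4 and 16 are exposed to acid and can close to chromans.
- All three C5 units must be in place on an unprotected polyphenol before closure, so the prenylation problem is moved, not solved.

Key step: step 9

## Route

Assumption: 1, 3, 8 and 11 are taken as commercial; in step 2 the (R)-ligand is assumed to give the (2S)-ketone, by analogy with the (S)-ligand giving (R)-3-aryl ketones from cyclic enones, and the other ligand enantiomer is used if the sense proves opposite.

Step 1
Reactants: 1 7-hydroxy-4H-chromen-4-one
Product: 2 7-[(triisopropylsilyl)oxy]-4H-chromen-4-one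
Conditions: i-Pr3SiCl, imidazole, DMF, 0 °C to rt
Reagents that add atoms: chlorotriisopropylsilane, CC(C)[Si](Cl)(C(C)C)C(C)C
Why: Standard silylation of an acidic phenol; the triisopropylsilyl ether should survive hydride, cold acid and hydrogenolysis and later leave with fluoride while tertiary allyl ethers stay.

Step 2
Reactants: 2 7-[(triisopropylsilyl)oxy]-4H-chromen-4-one; 3 [3,4-bis(benzyloxy)phenyl]boronic acid
Product: 4 (2S)-2-[3,4-bis(benzyloxy)phenyl]-7-[(triisopropylsilyl)oxy]-2,3-dihydro-4H-chromen-4-one
Conditions: Pd(OCOCF3)2 (5 mol%), (R)-4-tert-butyl-2-(pyridin-2-yl)-4,5-dihydrooxazole (6 mol%), NH4PF6 (30 mol%), H2O (5 equiv), ClCH2CH2Cl, 60 °C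
Reagents that add atoms: none
Why: Palladium-catalysed asymmetric conjugate addition of an arylboronic acid to a chromone: a cationic aryl complex of divalent palladium inserts across C2=C3 and the palladium enolate is protonated; the pyridine–oxazoline ligand selects the enone face and should set C2 as S, and 3 has no ortho substituent to slow transmetalation.

Step 3
Reactants: 4 (2S)-2-[3,4-bis(benzyloxy)phenyl]-7-[(triisopropylsilyl)oxy]-2,3-dihydro-4H-chromen-4-one
Product: 5 (2S,4S)-2-[3,4-bis(benzyloxy)phenyl]-7-[(triisopropylsilyl)oxy]chroman-4-ol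
Conditions: NaBH4, MeOH/THF, 0 °C
Reagents that add atoms: none
Why: Borohydride reduction of an aryl ketone; hydride should add anti to the pseudo-equatorial 2-aryl group to give mainly the cis alcohol, the C4 configuration is irrelevant because C4 becomes CH2 in step 4, and the low temperature should keep the flavanone from opening to the chalcone so that C2 is untouched.

Step 4
Reactants: 5 (2S,4S)-2-[3,4-bis(benzyloxy)phenyl]-7-[(triisopropylsilyl)oxy]chroman-4-ol
Product: 6 (2S)-2-[3,4-bis(benzyloxy)phenyl]-7-[(triisopropylsilyl)oxy]chroman
Conditions: Et3SiH, CF3CO2H, CH2Cl2, −20 to 0 °C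
Reagents that add atoms: none
Why: Ionic hydrogenation (Kursanov–Parnes deoxygenation) of a benzylic alcohol: the C4 cation is stabilised by O1 (ortho) and O7 (para) and is captured by silane hydride, whereas ionisation of O1–C2 needs protonation of an aryl ether oxygen and should not compete at low temperature, so C2 stays S.

Step 5
Reactants: 6 (2S)-2-[3,4-bis(benzyloxy)phenyl]-7-[(triisopropylsilyl)oxy]chroman
Product: 7 4-[(2S)-7-[(triisopropylsilyl)oxy]chroman-2-yl]benzene-1,2-diol
Conditions: H2 (1 atm), Pd/C (10%), EtOAc, rt
Reagents that add atoms: none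
Why: Hydrogenolysis of benzyl aryl ethers, placed before any C=C bond exists; the neutral medium and short contact time should spare the benzylic O1–C2 bond, and the silyl ether is inert.

Step 6
Reactants: 8 2-methylbut-3-en-2-ol
Product: 9 tert-butyl 2-methylbut-3-en-2-yl carbonate
Conditions: n-BuLi, THF, −78 °C; then Boc2O, −78 °C to rt
Reagents that add atoms: di-tert-butyl dicarbonate, CC(C)(C)OC(=O)OC(=O)OC(C)(C)C
Why: Acylation of the lithium alkoxide of a tertiary allylic alcohol gives the mixed carbonate, the usual leaving group for palladium allyl chemistry.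

Step 7
Reactants: 7 4-[(2S)-7-[(triisopropylsilyl)oxy]chroman-2-yl]benzene-1,2-diol; 9 tert-butyl 2-methylbut-3-en-2-yl carbonate
Product: 10 (2S)-2-[3,4-bis(2-methylbut-3-en-2-yloxy)phenyl]-7-[(triisopropylsilyl)oxy]chroman
Conditions: Pd(PPh3)4 (10 mol%), 9 (5 equiv), THF, 0–5 °C, Ar
Reagents that add atoms: none
Why: Tsuji–Trost allylic etherification: zerovalent palladium ionises 9 to a 1,1-dimethylallyl complex, carbon dioxide and tert-butoxide, which deprotonates the phenol; under kinetic control at low temperature the phenoxide should attack the more substituted allyl terminus, a mode known for catechols.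

Step 8
Reactants: 10 (2S)-2-[3,4-bis(2-methylbut-3-en-2-yloxy)phenyl]-7-[(triisopropylsilyl)oxy]chroman; 11 1-bromo-3-methylbut-2-ene
Product: 13 (2S)-2-[3,4-bis(2-methylbut-3-en-2-yloxy)phenyl]-7-(3-methylbut-2-enyloxy)chroman, via tetrabutylammonium chroman-7-olate 12 (not isolated)
Conditions: Bu4NF (1.1 equiv), THF, 0 °C; then 11 (1.5 equiv), 0 °C to rt
Reagents that add atoms: none
Why: Fluoride cleaves the aryl silyl ether to the ammonium phenoxide, which is alkylated in the same flask by Williamson etherification; the tertiary allyl ethers are stable to base and do not rearrange at or below room temperature.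

Step 9
Reactants: 13 (2S)-2-[3,4-bis(2-methylbut-3-en-2-yloxy)phenyl]-7-(3-methylbut-2-enyloxy)chroman
Product: 15 (2S)-2-[3,4-diacetoxy-2,5-bis(3-methylbut-2-enyl)phenyl]-6-(2-methylbut-3-en-2-yl)chroman-7-yl acetate, via ring-B diacetate 14 (not isolated)
Conditions: Ac2O, NaOAc, PhNEt2, sealed tube, Ar, 120 °C then 195 °C
Reagents that add atoms: acetic anhydride, CC(=O)OC(C)=O
Why: Three aromatic Claisen rearrangements ([3,3] shifts through chair-like transition states, each followed by enolisation of the ortho-dienone) run in one flask: at 120 °C the tertiary ethers on O3′ and O4′ deliver their C5 units with allyl inversion to C2′ and C5′ as prenyl groups (14 after acetylation), and at 195 °C the prenyl ether on O7 delivers its unit to C6 as the 2-methylbut-3-en-2-yl group. The closest known reaction types are the thermal rearrangement of aryl 1,1-dimethylallyl ethers to ortho-prenylphenols and of aryl prenyl ethers to ortho-(1,1-dimethylallyl)phenols in an anhydride/dialkylaniline medium that acylates each phenol as it forms. No ring is closed and no stereocentre is created; C2 should pass unchanged because the medium contains nothing that opens ring C and the 4′-oxygen is acetylated as soon as it is freed, which shuts the para-quinone methide path to epimerisation. On ring B the regiochemistry is fixed by the substrate: O3′ has only C2′ and O4′ has only C5′ as a hydrogen-bearing ortho carbon, and migration to the oxygen-bearing ortho carbon gives a dienone that cannot enolise and can return by the reverse shift. On ring A the step needs C6 over C8: C6 is para to O1, the position favoured by a meta alkoxy group, and the new quaternary carbon is less crowded beside C5–H than between O1 and O7. Acetylation in the flask removes the phenolic O–H and so should block the abnormal Claisen rearrangement of the ortho-(1,1-dimethylallyl)phenol, cyclisation of phenols onto the new alkenes, and catechol oxidation. The two temperature stages ensure that the labile tertiary ethers have reacted before the flask reaches 195 °C.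

Step 10
Reactants: 15 (2S)-2-[3,4-diacetoxy-2,5-bis(3-methylbut-2-enyl)phenyl]-6-(2-methylbut-3-en-2-yl)chroman-7-yl acetate
Product: 16 4-[(2S)-7-hydroxy-6-(2-methylbut-3-en-2-yl)chroman-2-yl]-3,6-bis(3-methylbut-2-enyl)benzene-1,2-diol
Conditions: NH3 (7 M in MeOH, degassed), 0 °C to rt, Ar
Reagents that add atoms: none
Why: Ammonolysis of aryl acetates; the cold, weakly basic, oxygen-free medium should free the three phenols without opening ring C at C2 and without oxidising the catechol.

## Compound list

1 | 7-hydroxy-4H-chromen-4-one | O=c1ccoc2cc(O)ccc12 | starting material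
2 | 7-[(triisopropylsilyl)oxy]-4H-chromen-4-one | CC(C)[Si](Oc1ccc2c(c1)occc2=O)(C(C)C)C(C)C | intermediate
3 | [3,4-bis(benzyloxy)phenyl]boronic acid | OB(O)c1ccc(OCc2ccccc2)c(OCc2ccccc2)c1 | starting material
4 | (2S)-2-[3,4-bis(benzyloxy)phenyl]-7-[(triisopropylsilyl)oxy]-2,3-dihydro-4H-chromen-4-one | O=C1C[C@@H](c2ccc(OCc3ccccc3)c(OCc3ccccc3)c2)Oc2cc(O[Si](C(C)C)(C(C)C)C(C)C)ccc12 | intermediate
5 | (2S,4S)-2-[3,4-bis(benzyloxy)phenyl]-7-[(triisopropylsilyl)oxy]chroman-4-ol | O[C@H]1C[C@@H](c2ccc(OCc3ccccc3)c(OCc3ccccc3)c2)Oc2cc(O[Si](C(C)C)(C(C)C)C(C)C)ccc12 | intermediate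
6 | (2S)-2-[3,4-bis(benzyloxy)phenyl]-7-[(triisopropylsilyl)oxy]chroman | CC(C)[Si](Oc1ccc2c(c1)O[C@H](c1ccc(OCc3ccccc3)c(OCc3ccccc3)c1)CC2)(C(C)C)C(C)C | intermediate
7 | 4-[(2S)-7-[(triisopropylsilyl)oxy]chroman-2-yl]benzene-1,2-diol | CC(C)[Si](Oc1ccc2c(c1)O[C@H](c1ccc(O)c(O)c1)CC2)(C(C)C)C(C)C | intermediate
8 | 2-methylbut-3-en-2-ol | CC(C)(O)C=C | starting material
9 | tert-butyl 2-methylbut-3-en-2-yl carbonate | CC(C)(C)OC(=O)OC(C)(C)C=C | intermediate
10 | (2S)-2-[3,4-bis(2-methylbut-3-en-2-yloxy)phenyl]-7-[(triisopropylsilyl)oxy]chroman | CC(C)[Si](Oc1ccc2c(c1)O[C@H](c1ccc(OC(C)(C)C=C)c(OC(C)(C)C=C)c1)CC2)(C(C)C)C(C)C | intermediate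
11 | 1-bromo-3-methylbut-2-ene (prenyl bromide) | CC(C)=CCBr | starting material
12 | tetrabutylammonium (2S)-2-[3,4-bis(2-methylbut-3-en-2-yloxy)phenyl]chroman-7-olate | CCCC[N+](CCCC)(CCCC)CCCC.[O-]c1ccc2c(c1)O[C@H](c1ccc(OC(C)(C)C=C)c(OC(C)(C)C=C)c1)CC2 | intermediate
13 | (2S)-2-[3,4-bis(2-methylbut-3-en-2-yloxy)phenyl]-7-(3-methylbut-2-enyloxy)chroman | CC(C)=CCOc1ccc2c(c1)O[C@H](c1ccc(OC(C)(C)C=C)c(OC(C)(C)C=C)c1)CC2 | intermediate
14 | 3,6-bis(3-methylbut-2-enyl)-4-[(2S)-7-(3-methylbut-2-enyloxy)chroman-2-yl]-1,2-phenylene diacetate | CC(C)=CCOc1ccc2c(c1)O[C@H](c1cc(CC=C(C)C)c(OC(C)=O)c(OC(C)=O)c1CC=C(C)C)CC2 | intermediate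
15 | (2S)-2-[3,4-diacetoxy-2,5-bis(3-methylbut-2-enyl)phenyl]-6-(2-methylbut-3-en-2-yl)chroman-7-yl acetate | C=CC(C)(C)c1cc2c(cc1OC(C)=O)O[C@H](c1cc(CC=C(C)C)c(OC(C)=O)c(OC(C)=O)c1CC=C(C)C)CC2 | intermediate
16 | 4-[(2S)-7-hydroxy-6-(2-methylbut-3-en-2-yl)chroman-2-yl]-3,6-bis(3-methylbut-2-enyl)benzene-1,2-diol (CNP0118330.1) | C=CC(C)(C)c1cc2c(cc1O)O[C@H](c1cc(CC=C(C)C)c(O)c(O)c1CC=C(C)C)CC2 | target

## Step count and least certain steps

Total: 10 steps. Longest linear sequence: 9 steps (steps 1–5 and 7–10 from 1); step 6 is a one-step side branch.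

**Step 9 (key step).** The ring-A shift needs about 195 °C, and at that temperature migration to C8 instead of C6 and loss of the C5 unit by fragmentation of the O7 ether can divert material. On ring B, migration to an oxygen-bearing carbon followed by intramolecular Diels–Alder capture of the dienone is a lesser risk. Ring A is the most likely point of failure because its selectivity rests on an electronic and steric preference, not on a blocked position.

Fallback (sets out from 7, returns at 15): the C6–C bond is made by cross-coupling at a position fixed by bromination, and only the two low-temperature shifts are kept.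
- Acetylation of 7 (Ac2O, pyridine) should give 4-[(2S)-7-[(triisopropylsilyl)oxy]chroman-2-yl]-1,2-phenylene diacetate F1.
- Buffered fluoride (Bu4NF, AcOH, THF, 0 °C) should give 4-[(2S)-7-hydroxychroman-2-yl]-1,2-phenylene diacetate F2.
- NBS in MeCN at 0 °C should brominate ring A ortho to the phenol and para to O1, ring B being deactivated by its acetates, to give 4-[(2S)-6-bromo-7-hydroxychroman-2-yl]-1,2-phenylene diacetate F3.
- Suzuki–Miyaura coupling with 3-methylbut-2-enylboronic acid pinacol ester, under conditions known to couple allylboron reagents at the γ-carbon (Pd(OAc)2, 1,1′-bis(di-tert-butylphosphino)ferrocene, aqueous K3PO4, THF, 60 °C; the acetates are hydrolysed in the same flask), should give 4-[(2S)-7-hydroxy-6-(2-methylbut-3-en-2-yl)chroman-2-yl]benzene-1,2-diol F4.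
- The conditions of step 7 should etherify only the catechol oxygens, because O7 is now flanked by the quaternary carbon, to give (2S)-2-[3,4-bis(2-methylbut-3-en-2-yloxy)phenyl]-6-(2-methylbut-3-en-2-yl)chroman-7-ol F5.
- Heating F5 at 120 °C in Ac2O/NaOAc/PhNEt2 performs the two ring-B shifts and acetylates all three oxygens, which gives 15.

**Step 2.** The 7-silyloxy group lowers the electrophilicity of the chromone, so conversion may stall. Protodeboronation of the electron-rich boronic acid, partial loss of the silyl group in the aqueous hexafluorophosphate medium, and insufficient facial selectivity are the other failure processes.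

Fallback (sets out from 2 and 3, returns at 5): the same addition with achiral 2,2′-bipyridine in place of the chiral ligand should give racemic 2-[3,4-bis(benzyloxy)phenyl]-7-[(triisopropylsilyl)oxy]-2,3-dihydro-4H-chromen-4-one F6. Noyori asymmetric transfer hydrogenation (RuCl(p-cymene)[(S,S)-TsDPEN], HCO2H/Et3N, EtOAc, rt) then serves as a kinetic resolution: the (2S)-ketone should be reduced to 5, and the slow-reacting (2R)-2-[3,4-bis(benzyloxy)phenyl]-7-[(triisopropylsilyl)oxy]-2,3-dihydro-4H-chromen-4-one F7 is separated. The cost is at most half of the material.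

**Step 4.** Ionisation of O1–C2, supported by the 4′-benzyloxy group, may compete with ionisation at C4. That would lead to ring opening with hydride capture or to loss of configuration at C2.

Fallback (sets out from 5, returns at 6): radical Barton–McCombie deoxygenation, which involves no cation. 1,1′-Thiocarbonyldiimidazole (DMAP, CH2Cl2, rt) should give O-[(2S,4S)-2-[3,4-bis(benzyloxy)phenyl]-7-[(triisopropylsilyl)oxy]chroman-4-yl] 1H-imidazole-1-carbothioate F8, and Bu3SnH/AIBN in toluene at 80 °C should reduce it to 6.

**Step 7.** The tertiary ethers form under kinetic control and may isomerise to the linear prenyl ethers on the catalyst. The second etherification beside the first bulky ether may be incomplete, and C-allylation of the electron-rich catechol is possible.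

Fallback (sets out from 7, returns at 10): copper-catalysed propargylation followed by semihydrogenation. 2-Methylbut-3-yn-2-ol is activated in the flask as its trifluoroacetate ((CF3CO)2O, DBU) and reacts with 7 (CuCl2 catalytic, DBU, MeCN, 0 °C) to give (2S)-2-[3,4-bis(2-methylbut-3-yn-2-yloxy)phenyl]-7-[(triisopropylsilyl)oxy]chroman F9. Hydrogenation over Pd/CaCO3 poisoned with Pb(OAc)2 (quinoline, EtOAc, rt) should reduce both alkynes to the alkenes of 10.

## Further compounds

F1 | step 9 | 4-[(2S)-7-[(triisopropylsilyl)oxy]chroman-2-yl]-1,2-phenylene diacetate | CC(C)[Si](Oc1ccc2c(c1)O[C@H](c1ccc(OC(C)=O)c(OC(C)=O)c1)CC2)(C(C)C)C(C)C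
F2 | step 9 | 4-[(2S)-7-hydroxychroman-2-yl]-1,2-phenylene diacetate | Oc1ccc2c(c1)O[C@H](c1ccc(OC(C)=O)c(OC(C)=O)c1)CC2
F3 | step 9 | 4-[(2S)-6-bromo-7-hydroxychroman-2-yl]-1,2-phenylene diacetate | Brc1cc2c(cc1O)O[C@H](c1ccc(OC(C)=O)c(OC(C)=O)c1)CC2
F4 | step 9 | 4-[(2S)-7-hydroxy-6-(2-methylbut-3-en-2-yl)chroman-2-yl]benzene-1,2-diol | C=CC(C)(C)c1cc2c(cc1O)O[C@H](c1ccc(O)c(O)c1)CC2
F5 | step 9 | (2S)-2-[3,4-bis(2-methylbut-3-en-2-yloxy)phenyl]-6-(2-methylbut-3-en-2-yl)chroman-7-ol | C=CC(C)(C)c1cc2c(cc1O)O[C@H](c1ccc(OC(C)(C)C=C)c(OC(C)(C)C=C)c1)CC2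
F6 | step 2 | racemic 2-[3,4-bis(benzyloxy)phenyl]-7-[(triisopropylsilyl)oxy]-2,3-dihydro-4H-chromen-4-one | O=C1CC(c2ccc(OCc3ccccc3)c(OCc3ccccc3)c2)Oc2cc(O[Si](C(C)C)(C(C)C)C(C)C)ccc12
F7 | step 2 | (2R)-2-[3,4-bis(benzyloxy)phenyl]-7-[(triisopropylsilyl)oxy]-2,3-dihydro-4H-chromen-4-one | O=C1C[C@H](c2ccc(OCc3ccccc3)c(OCc3ccccc3)c2)Oc2cc(O[Si](C(C)C)(C(C)C)C(C)C)ccc12
F8 | step 4 | O-[(2S,4S)-2-[3,4-bis(benzyloxy)phenyl]-7-[(triisopropylsilyl)oxy]chroman-4-yl] 1H-imidazole-1-carbothioate | S=C(O[C@H]1C[C@@H](c2ccc(OCc3ccccc3)c(OCc3ccccc3)c2)Oc2cc(O[Si](C(C)C)(C(C)C)C(C)C)ccc12)n1ccnc1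
F9 | step 7 | (2S)-2-[3,4-bis(2-methylbut-3-yn-2-yloxy)phenyl]-7-[(triisopropylsilyl)oxy]chroman | CC(C)[Si](Oc1ccc2c(c1)O[C@H](c1ccc(OC(C)(C)C#C)c(OC(C)(C)C#C)c1)CC2)(C(C)C)C(C)C
A1 | alternative 1 | (1R)-1-[3,4-bis(methoxymethoxy)-2,5-bis(3-methylbut-2-enyl)phenyl]-3-[2-hydroxy-4-(methoxymethoxy)-5-(2-methylbut-3-en-2-yl)phenyl]propan-1-ol | O[C@@H](c1cc(CC=C(C)C)c(OCOC)c(OCOC)c1CC=C(C)C)CCc1cc(C(C)(C)C=C)c(OCOC)cc1O
A2 | alternative 2 | 1-ethenyl-3,4-bis(methoxymethoxy)-2,5-bis(3-methylbut-2-enyl)benzene | C=Cc1cc(CC=C(C)C)c(OCOC)c(OCOC)c1CC=C(C)C
A3 | alternative 2 | 6-methylidene-4-(2-methylbut-3-en-2-yl)-3-[(triisopropylsilyl)oxy]cyclohexa-2,4-dien-1-one | C=C1C=C(C(C)(C)C=C)C(O[Si](C(C)C)(C(C)C)C(C)C)=CC1=O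
A4 | alternative 3 | racemic 4-[3-[2,4-dihydroxy-5-(2-methylbut-3-en-2-yl)phenyl]-1-hydroxypropyl]-3,6-bis(3-methylbut-2-enyl)benzene-1,2-diol | OC(c1cc(CC=C(C)C)c(O)c(O)c1CC=C(C)C)CCc1cc(C(C)(C)C=C)c(O)cc1O
A5 | alternative 3 | 4-[3-[2,4-dihydroxy-5-(2-methylbut-3-en-2-yl)phenyl]propylidene]-2-hydroxy-3,6-bis(3-methylbut-2-enyl)cyclohexa-2,5-dien-1-one | O=C1C(O)=C(CC=C(C)C)C(=CCCc2cc(C(C)(C)C=C)c(O)cc2O)C=C1CC=C(C)C
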